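# Irigenin by aryne insertion into a β‑methoxyacrylic acid: synthesis proposal

## The problem

Irigenin (20) is an achiral isoflavone, so everything to be solved is regiochemical. Ring A is a pentasubstituted benzene with four contiguous oxygens (O1 on C8a, OH on C7, OMe on C6, OH on C5), the acyl carbon C4 on C4a and a single C–H at C8. The classical ring A precursors, aryl ketones of 2‑methoxyphloroglucinol, carry two hydroxyls ortho to the acyl group. Nothing in them decides whether ring C closes onto the oxygen beside C8–H (6‑methoxy series, wanted) or onto the one beside the methoxy carbon (8‑methoxy series).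

The oxygens must also be told apart: one methyl ether between two free hydroxyls in ring A, one free hydroxyl beside two methyl ethers in ring B. Selective demethylation delivers neither pattern reliably, so the methyl ethers must be present from the start and the three hydroxyls carried under one removable group. Rings A and B are joined through ring C, which requires the bonds O1–C8a, C4–C4a, O1–C2 and C3–C1'. The finished 5,7‑dihydroxy‑6‑methoxychromone opens at C2 with hydroxide, can open and reclose to the 8‑methoxy isomer in hot strong acid (Wessely–Moser rearrangement), and is easily oxidised, so the end game must be short and mild.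

The feature the plan exploits: the adjacent ring A carbons C8a and C4a carry the two ends of one carboxyl unit, an oxygen (O1) and an acyl carbon (C4), with C5–O on the C4a flank and C8–H on the C8a flank. This is the pattern a 3‑alkoxyaryne returns when it inserts into the C–O bond of a carboxylate. The O1–C2H=C3 enol ether of ring C is the β‑alkoxy group of an acrylic acid. With the same protecting group on O5 and O7, the phenol behind that aryne (C8a–OH para to C6–OMe) is mirror‑symmetric.

## Retrosynthesis

**20 ⇒ 19.** The three O–H bonds at C5, C7 and C3' are traced back to methoxymethyl (MOM) ethers in 19. The group has to survive fluoride at 125 °C, butyllithium and hydroxide. It must also have no aromatic C–H, because benzyl ethers would compete in the C–H borylations used below. It leaves under acid far milder than what opens ring C. The forward reaction is an acetal exchange in acidic methanol.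

**19 ⇒ 8 + 16 (key disconnection).** Three bonds are cut at once: O1–C8a, C4–C4a and O1–C2. Ring A becomes aryne 17, generated from silyl triflate 8, and the rest becomes the β‑methoxyacrylic acid 16, which carries O1, C2, C3, C4, the carbonyl oxygen and ring B. Cutting only C3–C1' (coupling onto a preformed chromone) or only C2 (deoxybenzoin closure) leaves the real problem untouched, namely acylating a tetraoxygenated ring at a defined position and closing onto a defined oxygen. Here the C5 alkoxy group of the aryne decides both. The precursors are a tetrasubstituted benzene with no carbon substituent and an open‑chain acid. The forward reaction must add the carboxylate oxygen at C8a, transfer the acyl group to C4a to give ketophenolate 18, and close ring C by addition–elimination at C2.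

**8 ⇒ 5 ⇒ 4.** The C4a–Si and O–S bonds of 8 are traced back to bromophenol 5 (silylation, bromine–lithium exchange with retro‑Brook shift, triflation), and the C–Br bond to phenol 4. Because 4 is mirror‑symmetric, its two ortho positions are equivalent and the para position is blocked. The bromination that fixes the future C4a therefore has only one possible outcome. The 6‑methoxy/8‑methoxy question is settled here, before any ring is closed.

**4 ⇒ 2 ⇒ 1.** The C–O bond that becomes O1–C8a is made by iridium‑catalysed C–H borylation of 2 and oxidation of boronate 3. C5 of 2 is the only C–H without an ortho substituent. Compound 2 is the bis‑MOM ether of commercial 2‑methoxyresorcinol (1), which already holds the C6 methyl ether between the two future hydroxyls.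

**16 ⇒ 15 ⇒ 11 + 14.** The acid comes from ester 15 by saponification. The C3–C1' bond (target numbering) is cut to arylboronate 11 and the α‑iodo‑β‑methoxyacrylate 14. This vinyl iodide delivers C2, C3 and C4 at their final oxidation levels in one coupling. The usual alternative is to homologate a benzaldehyde to an arylacetate and then formylate and methylate it, which takes several steps.

**11 ⇒ 10 ⇒ 9 and 14 ⇒ 12.** Boronate 11 is reached by the same sterically controlled C–H borylation, now on the MOM ether 10 of commercial 2,3‑dimethoxyphenol (9). Ring B's substitution pattern is bought rather than made. Iodide 14 comes from commercial methyl (E)‑3‑methoxyacrylate (12) by iodination–elimination.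

## Roads not taken

**Alternative 1:** Cut C2 out of ring C together with C4–C4a (the deoxybenzoin route, the one most chemists would draw first). Houben–Hoesch acylation of 2‑methoxyphloroglucinol A1 with (3‑hydroxy‑4,5‑dimethoxyphenyl)acetonitrile A2 would give deoxybenzoin A3. A one‑carbon electrophile (a formamide acetal or an activated formamide) would then close ring C. In A3 the ketone is flanked by two free hydroxyls, one beside the methoxy carbon and one beside C–H, and no structural element tells the formyl unit which to use. The target and its 8‑methoxy isomer A4 are both open, and acid can interconvert them. A1 is not a bulk chemical, and A2 needs a multi‑step homologation. The chosen plan removes the ambiguity by mechanism (aryne polarisation) and builds ring B's side chain in one coupling.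

**Alternative 2:** Cut C3–C1'. Suzuki–Miyaura coupling of 3‑iodochromone A5 with boronate 11 under zerovalent palladium would give 19. A5 comes from 2‑hydroxyacetophenone A6 through its enaminone and iodine‑induced cyclisation. The coupling is reliable but forms one bond and decides nothing about ring A. A6 is the hard part: by classical means it requires acylating a differentiated tetraoxygenated benzene and leaving exactly the right ortho hydroxyl free. That is three linear steps after A6, against one step from 8 in the chosen plan, which also sets the regiochemistry.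

**Alternative 3:** Form C3–C1' by a 1,2‑aryl shift. Claisen–Schmidt condensation of A6 with aldehyde A7 would give the 2'‑hydroxychalcone A8. Oxidative rearrangement with Tl(NO3)3 in methanol (or a hypervalent iodine reagent) would move ring B from the β‑ to the α‑carbon and give acetal A9, which closes to 19 in acid. This needs A6 again, uses a stoichiometric toxic oxidant on two very electron‑rich rings, and spends three steps after A6 on bonds the aryne annulation makes in one.

Key step: step 10

## Route

Assumption: 1, 9 and 12 are taken as commercial. The target has no stereocentre; the only stereodescriptors in the route are the alkene geometries of 12–16, which are erased in step 10.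

**Step 1**
Reactants: 1 2‑methoxyresorcinol (2‑methoxybenzene‑1,3‑diol)
Product: 2 2‑methoxy‑1,3‑bis(methoxymethoxy)benzene
Conditions: MOMCl, i‑Pr2NEt, CH2Cl2, 0 °C to rt
Reagents that add atoms: chloromethyl methyl ether, COCCl
Why: O‑alkylation of both phenols (MOM ether formation); MOM has no aryl C–H to compete in step 2 and tolerates fluoride, butyllithium and hydroxide.

**Step 2**
Reactants: 2 2‑methoxy‑1,3‑bis(methoxymethoxy)benzene
Product: 4 4‑methoxy‑3,5‑bis(methoxymethoxy)phenol, via arylboronate 3 (not isolated)
Conditions: [Ir(OMe)(cod)]2 (cat.), dtbpy, B2pin2 (0.6 equiv), THF, 80 °C; then 30% aq. H2O2, NaOH, 0 °C; NH4Cl work‑up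
Reagents that add atoms: bis(pinacolato)diboron, CC1(C)OB(OC1(C)C)B1OC(C)(C)C(C)(C)O1 (boron of intermediate 3 only); hydrogen peroxide, OO (the phenol oxygen)
Why: Iridium‑catalysed aromatic C–H borylation is sterically controlled, and C5 is the only C–H of 2 without an ortho substituent; oxidation of the C–B bond then gives the phenol at the same carbon. The product is mirror‑symmetric, which step 3 relies on.

**Step 3**
Reactants: 4 4‑methoxy‑3,5‑bis(methoxymethoxy)phenol
Product: 5 2‑bromo‑4‑methoxy‑3,5‑bis(methoxymethoxy)phenol
Conditions: NBS (1.0 equiv), CH2Cl2, −78 to −20 °C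
Reagents that add atoms: N‑bromosuccinimide, O=C1CCC(=O)N1Br
Why: Electrophilic aromatic bromination ortho to the free hydroxyl; the para position is blocked by OMe and the two ortho positions are equivalent by symmetry, so monobromination can give only one regioisomer.

**Step 4**
Reactants: 5 2‑bromo‑4‑methoxy‑3,5‑bis(methoxymethoxy)phenol
Product: 8 4‑methoxy‑3,5‑bis(methoxymethoxy)‑2‑(trimethylsilyl)phenyl trifluoromethanesulfonate, via aryl silyl ether 6 (not isolated), via lithium phenolate 7 (not isolated)
Conditions: HMDS, THF, 70 °C, then concentrate; n‑BuLi, THF, −100 to −78 °C; Tf2O, −100 °C, cold NaHCO3 quench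
Reagents that add atoms: hexamethyldisilazane, C[Si](C)(C)N[Si](C)(C)C; trifluoromethanesulfonic anhydride, O=S(=O)(OS(=O)(=O)C(F)(F)F)C(F)(F)F
Why: O‑silylation, bromine–lithium exchange with 1,3 O‑to‑C silyl migration (retro‑Brook rearrangement) and O‑triflation of the resulting phenolate, the standard one‑flask route to 2‑(trimethylsilyl)aryl triflates. Exchange at −100 °C should outrun lithiation next to the MOM groups.

**Step 5**
Reactants: 9 2,3‑dimethoxyphenol
Product: 10 1,2‑dimethoxy‑3‑(methoxymethoxy)benzene
Conditions: MOMCl, i‑Pr2NEt, CH2Cl2, 0 °C to rt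
Reagents that add atoms: chloromethyl methyl ether, COCCl
Why: MOM ether formation on the single phenol; this oxygen becomes the free 3'‑hydroxyl of the target.

**Step 6**
Reactants: 10 1,2‑dimethoxy‑3‑(methoxymethoxy)benzene
Product: 11 2‑[3,4‑dimethoxy‑5‑(methoxymethoxy)phenyl]‑4,4,5,5‑tetramethyl‑1,3,2‑dioxaborolane
Conditions: [Ir(OMe)(cod)]2 (cat.), dtbpy, B2pin2 (0.6 equiv), THF, 80 °C
Reagents that add atoms: bis(pinacolato)diboron, CC1(C)OB(OC1(C)C)B1OC(C)(C)C(C)(C)O1
Why: Sterically controlled iridium‑catalysed C–H borylation; C5 is the only C–H not ortho to an oxygen substituent, and it is the carbon that becomes C1' of ring B.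

**Step 7**
Reactants: 12 methyl (E)‑3‑methoxyprop‑2‑enoate
Product: 14 methyl (Z)‑2‑iodo‑3‑methoxyprop‑2‑enoate, via iodoacetate adduct 13 (not isolated)
Conditions: NIS, AcOH, CH2Cl2, rt; then Et3N, 0 °C to rt
Reagents that add atoms: N‑iodosuccinimide, O=C1CCC(=O)N1I; acetic acid, CC(=O)O (acetoxy group of intermediate 13 only)
Why: Iodoacetoxylation of the enol ether followed by amine‑induced elimination of acetic acid; the push–pull isomer with the ester trans to OMe is the stable one. The geometry is of no consequence later.

**Step 8**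
Reactants: 11 2‑[3,4‑dimethoxy‑5‑(methoxymethoxy)phenyl]‑4,4,5,5‑tetramethyl‑1,3,2‑dioxaborolane; 14 methyl (Z)‑2‑iodo‑3‑methoxyprop‑2‑enoate
Product: 15 methyl (E)‑2‑[3,4‑dimethoxy‑5‑(methoxymethoxy)phenyl]‑3‑methoxyprop‑2‑enoate
Conditions: Pd(PPh3)4 (5 mol %), K3PO4, 1,4‑dioxane/H2O, 90 °C
Reagents that add atoms: none
Why: Suzuki–Miyaura coupling of an electron‑poor vinyl iodide with an arylboronate, with retention of alkene geometry (the descriptor changes from Z to E only because the priorities change). It forms the future C3–C1' bond.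

**Step 9**
Reactants: 15 methyl (E)‑2‑[3,4‑dimethoxy‑5‑(methoxymethoxy)phenyl]‑3‑methoxyprop‑2‑enoate
Product: 16 (E)‑2‑[3,4‑dimethoxy‑5‑(methoxymethoxy)phenyl]‑3‑methoxyprop‑2‑enoic acid
Conditions: LiOH·H2O, THF/MeOH/H2O, 40 °C; then cold 1 M HCl to pH 4, 0 °C
Reagents that add atoms: lithium hydroxide, [Li+].[OH-]
Why: Saponification of the methyl ester by acyl substitution; the vinylogous carbonate is sluggish, hence gentle warming. Acidification only to pH 4 in the cold should spare the enol ether and the MOM group.

**Step 10**
Reactants: 8 4‑methoxy‑3,5‑bis(methoxymethoxy)‑2‑(trimethylsilyl)phenyl trifluoromethanesulfonate; 16 (E)‑2‑[3,4‑dimethoxy‑5‑(methoxymethoxy)phenyl]‑3‑methoxyprop‑2‑enoic acid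
Product: 19 3‑[3,4‑dimethoxy‑5‑(methoxymethoxy)phenyl]‑6‑methoxy‑5,7‑bis(methoxymethoxy)‑4H‑chromen‑4‑one, via aryne 17 (not isolated), via ketophenolate 18 (not isolated)
Conditions: CsF (4 equiv), 8 (1.5 equiv), THF, 125 °C, sealed tube
Reagents that add atoms: none
Why: Proposed new method: fluoride releases aryne 17 from 8; the carboxylate of 16 adds to the aryne carbon that becomes C8a, the aryl anion formed at C4a attacks the ester carbonyl (4‑exo‑trig) and the transient four‑membered alkoxide collapses to ketophenolate 18, a net insertion of the aryne into the acyl C–O bond; the phenolate then closes the pyranone ring by 6‑endo‑trig oxa‑Michael addition at C2 and E1cB loss of methoxide. The closest known reaction type is the fluoride‑induced insertion of arynes into the C–O bond of carboxylic acids to give 2‑hydroxyaryl ketones, which with arylpropiolic acids runs on to flavones by the same oxa‑Michael closure; new here is a β‑methoxyacrylic acid as partner, whose β‑carbon arrives at the formyl oxidation level and so delivers C2, C3, C4 and ring B in one operation. The regiochemistry needed (O at C8a, C at C4a) comes from the aryne: the C5 alkoxy group beside one aryne carbon withdraws inductively and distorts the triple bond, so the nucleophile attacks the distal carbon C8a (next to C8–H, also the less hindered one) and the charge develops at C4a beside that oxygen, with the C6 methoxy group meta to the charge reinforcing this. The second selectivity needed is carbonyl attack by the aryl anion rather than conjugate attack at the β‑carbon; the in‑plane sp2 lone pair reaches the adjacent ester carbonyl easily but not the π face of the remote β‑carbon, as the behaviour of unsaturated acids in the known insertion indicates. Acid 16 has no α‑hydrogen, so the aryl anion cannot be quenched by enolisation of the ester. No stereocentre is formed, and the enol ether geometry of 16 disappears in the addition–elimination.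

**Step 11**
Reactants: 19 3‑[3,4‑dimethoxy‑5‑(methoxymethoxy)phenyl]‑6‑methoxy‑5,7‑bis(methoxymethoxy)‑4H‑chromen‑4‑one
Product: 20 irigenin (5,7‑dihydroxy‑3‑(3‑hydroxy‑4,5‑dimethoxyphenyl)‑6‑methoxy‑4H‑chromen‑4‑one)
Conditions: 3 M HCl, MeOH/THF, 50 °C
Reagents that add atoms: none
Why: Acid‑catalysed acetal exchange removes all three MOM groups, the formaldehyde unit leaving as dimethoxymethane. These conditions are far milder than those that open ring C (Wessely–Moser rearrangement), so the 6‑methoxy placement should be retained.

## Compound list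

1 | 2‑methoxyresorcinol (2‑methoxybenzene‑1,3‑diol) | COc1c(O)cccc1O | starting material
2 | 2‑methoxy‑1,3‑bis(methoxymethoxy)benzene | COCOc1cccc(OCOC)c1OC | intermediate
3 | 2‑[4‑methoxy‑3,5‑bis(methoxymethoxy)phenyl]‑4,4,5,5‑tetramethyl‑1,3,2‑dioxaborolane (not isolated) | COCOc1cc(B2OC(C)(C)C(C)(C)O2)cc(OCOC)c1OC | intermediate
4 | 4‑methoxy‑3,5‑bis(methoxymethoxy)phenol | COCOc1cc(O)cc(OCOC)c1OC | intermediate
5 | 2‑bromo‑4‑methoxy‑3,5‑bis(methoxymethoxy)phenol | COCOc1cc(O)c(Br)c(OCOC)c1OC | intermediate
6 | [2‑bromo‑4‑methoxy‑3,5‑bis(methoxymethoxy)phenoxy]trimethylsilane (not isolated) | COCOc1cc(O[Si](C)(C)C)c(Br)c(OCOC)c1OC | intermediate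
7 | lithium 4‑methoxy‑3,5‑bis(methoxymethoxy)‑2‑(trimethylsilyl)phenolate (not isolated) | [Li+].COCOc1cc([O-])c([Si](C)(C)C)c(OCOC)c1OC | intermediate
8 | 4‑methoxy‑3,5‑bis(methoxymethoxy)‑2‑(trimethylsilyl)phenyl trifluoromethanesulfonate | COCOc1cc(OS(=O)(=O)C(F)(F)F)c([Si](C)(C)C)c(OCOC)c1OC | intermediate
9 | 2,3‑dimethoxyphenol | COc1cccc(O)c1OC | starting material
10 | 1,2‑dimethoxy‑3‑(methoxymethoxy)benzene | COCOc1cccc(OC)c1OC | intermediate
11 | 2‑[3,4‑dimethoxy‑5‑(methoxymethoxy)phenyl]‑4,4,5,5‑tetramethyl‑1,3,2‑dioxaborolane | COCOc1cc(B2OC(C)(C)C(C)(C)O2)cc(OC)c1OC | intermediate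
12 | methyl (E)‑3‑methoxyprop‑2‑enoate | CO/C=C/C(=O)OC | starting material
13 | methyl 3‑acetoxy‑2‑iodo‑3‑methoxypropanoate (not isolated; racemic, mixture of diastereomers) | COC(OC(C)=O)C(I)C(=O)OC | intermediate
14 | methyl (Z)‑2‑iodo‑3‑methoxyprop‑2‑enoate | CO/C=C(\I)C(=O)OC | intermediate
15 | methyl (E)‑2‑[3,4‑dimethoxy‑5‑(methoxymethoxy)phenyl]‑3‑methoxyprop‑2‑enoate | CO/C=C(\c1cc(OC)c(OC)c(OCOC)c1)C(=O)OC | intermediate
16 | (E)‑2‑[3,4‑dimethoxy‑5‑(methoxymethoxy)phenyl]‑3‑methoxyprop‑2‑enoic acid | CO/C=C(\c1cc(OC)c(OC)c(OCOC)c1)C(=O)O | intermediate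
17 | 4‑methoxy‑3,5‑bis(methoxymethoxy)benzyne (1,2‑didehydro‑4‑methoxy‑3,5‑bis(methoxymethoxy)benzene; not isolated) | COCOC1=CC#CC(OCOC)=C1OC | intermediate
18 | cesium 2‑{(E)‑2‑[3,4‑dimethoxy‑5‑(methoxymethoxy)phenyl]‑3‑methoxyprop‑2‑enoyl}‑4‑methoxy‑3,5‑bis(methoxymethoxy)phenolate (not isolated) | [Cs+].CO/C=C(\c1cc(OC)c(OC)c(OCOC)c1)C(=O)c1c([O-])cc(OCOC)c(OC)c1OCOC | intermediate
19 | 3‑[3,4‑dimethoxy‑5‑(methoxymethoxy)phenyl]‑6‑methoxy‑5,7‑bis(methoxymethoxy)‑4H‑chromen‑4‑one | COCOc1cc2occ(-c3cc(OC)c(OC)c(OCOC)c3)c(=O)c2c(OCOC)c1OC | intermediate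
20 | irigenin (5,7‑dihydroxy‑3‑(3‑hydroxy‑4,5‑dimethoxyphenyl)‑6‑methoxy‑4H‑chromen‑4‑one) | COc1cc(-c2coc3cc(O)c(OC)c(O)c3c2=O)cc(O)c1OC | target

## Step count and least certain steps

Total: 11 steps. Longest linear sequence: 6 steps (steps 1, 2, 3, 4, 10, 11; the ring B branch, steps 5, 6, 8, 9, 10, 11, is equally long).

**Step 10 (key step, bears the label "Proposed new method:").**
What may go wrong:
- The aryl anion at C4a may be protonated by the acid proton (carried as bifluoride) before it reaches the carbonyl, which stops the sequence at an aryl ester. The push–pull carboxyl of 16 is a poorer acyl acceptor than a simple acid, which raises this risk.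
- The aryl anion may attack the β‑carbon instead of the carbonyl, which leads toward a 3‑arylcoumarin skeleton.
- Liberated methoxide may consume the aryne.

Adjustments inside the plan would be the dried cesium salt of 16 and slow aryne release.

Fallback (known chemistry, no aryne), from 5 and 11, returning at 19. Double lithiation of 5 (n‑BuLi, 2.2 equiv, THF, −78 °C) and acylation with N‑methoxy‑N‑methylacetamide should give 1‑[2‑hydroxy‑5‑methoxy‑4,6‑bis(methoxymethoxy)phenyl]ethan‑1‑one F1 (identical with A6); the acetyl group enters where bromine was, so the regiochemistry is again the one fixed in step 3. Condensation with N,N‑dimethylformamide dimethyl acetal (toluene, 90 °C) gives (E)‑3‑(dimethylamino)‑1‑[2‑hydroxy‑5‑methoxy‑4,6‑bis(methoxymethoxy)phenyl]prop‑2‑en‑1‑one F2. Iodine (CHCl3, pyridine, rt) cyclises it to 3‑iodo‑6‑methoxy‑5,7‑bis(methoxymethoxy)‑4H‑chromen‑4‑one F3 (identical with A5). Suzuki–Miyaura coupling of F3 with 11 (Pd(dppf)Cl2, K2CO3, 1,2‑dimethoxyethane/H2O, 80 °C) gives 19. This costs four steps from 5 instead of two, and steps 7–9 fall away.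

**Step 3.**
What may go wrong: bromination may continue at the second ortho position, and the N‑bromo reagent may oxidise the 4‑methoxyphenol toward a quinone.

Fallback from 4, returning at 8 (it also bypasses step 4). Carbamoylation (Et2NCOCl, NaH, THF) gives 4‑methoxy‑3,5‑bis(methoxymethoxy)phenyl N,N‑diethylcarbamate F4. Directed ortho‑metalation (s‑BuLi, TMEDA, THF, −78 °C, then TMSCl) silylates the position between the carbamate and a MOM ether, which is doubly activated; the two such positions are equivalent. This gives 4‑methoxy‑3,5‑bis(methoxymethoxy)‑2‑(trimethylsilyl)phenyl N,N‑diethylcarbamate F5. LiAlH4 (THF, 0 °C) cleaves the carbamate to 4‑methoxy‑3,5‑bis(methoxymethoxy)‑2‑(trimethylsilyl)phenol F6. Deprotonation (n‑BuLi, −78 °C, giving phenolate 7) and Tf2O give 8. No electrophilic halogenation is involved.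

**Step 9.**
What may go wrong: hydroxide may add to the β‑carbon (addition–elimination) with subsequent loss of the formyl carbon, in place of acyl substitution. The enol ether or the MOM group may also be cleaved during acidification.

Fallback from 11, returning at 16, in which no ester is ever hydrolysed. Commercial (E)‑3‑methoxyprop‑2‑enoic acid F7 is treated with NIS/AcOH (CH2Cl2, rt) to give 3‑acetoxy‑2‑iodo‑3‑methoxypropanoic acid F8 (not isolated). Et3N eliminates acetic acid to give (Z)‑2‑iodo‑3‑methoxyprop‑2‑enoic acid F9. Suzuki–Miyaura coupling of F9 as its carboxylate with 11 (Pd(PPh3)4, K3PO4, 3 equiv, 1,4‑dioxane/H2O, 90 °C) and acidification to pH 4 give 16 directly.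

## Further compounds

F1 | step 10 | 1‑[2‑hydroxy‑5‑methoxy‑4,6‑bis(methoxymethoxy)phenyl]ethan‑1‑one | CC(=O)c1c(O)cc(OCOC)c(OC)c1OCOC
F2 | step 10 | (E)‑3‑(dimethylamino)‑1‑[2‑hydroxy‑5‑methoxy‑4,6‑bis(methoxymethoxy)phenyl]prop‑2‑en‑1‑one | CN(C)/C=C/C(=O)c1c(O)cc(OCOC)c(OC)c1OCOC
F3 | step 10 | 3‑iodo‑6‑methoxy‑5,7‑bis(methoxymethoxy)‑4H‑chromen‑4‑one | COCOc1cc2occ(I)c(=O)c2c(OCOC)c1OC
F4 | step 3 | 4‑methoxy‑3,5‑bis(methoxymethoxy)phenyl N,N‑diethylcarbamate | CCN(CC)C(=O)Oc1cc(OCOC)c(OC)c(OCOC)c1
F5 | step 3 | 4‑methoxy‑3,5‑bis(methoxymethoxy)‑2‑(trimethylsilyl)phenyl N,N‑diethylcarbamate | CCN(CC)C(=O)Oc1cc(OCOC)c(OC)c(OCOC)c1[Si](C)(C)C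
F6 | step 3 | 4‑methoxy‑3,5‑bis(methoxymethoxy)‑2‑(trimethylsilyl)phenol | COCOc1cc(O)c([Si](C)(C)C)c(OCOC)c1OC
F7 | step 9 | (E)‑3‑methoxyprop‑2‑enoic acid (commercial) | CO/C=C/C(=O)O
F8 | step 9 | 3‑acetoxy‑2‑iodo‑3‑methoxypropanoic acid (not isolated; racemic, mixture of diastereomers) | COC(OC(C)=O)C(I)C(=O)O
F9 | step 9 | (Z)‑2‑iodo‑3‑methoxyprop‑2‑enoic acid | CO/C=C(\I)C(=O)O
A1 | alternative 1 | 2‑methoxyphloroglucinol (2‑methoxybenzene‑1,3,5‑triol) | COc1c(O)cc(O)cc1O
A2 | alternative 1 | (3‑hydroxy‑4,5‑dimethoxyphenyl)acetonitrile | COc1cc(CC#N)cc(O)c1OC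
A3 | alternative 1 | 2‑(3‑hydroxy‑4,5‑dimethoxyphenyl)‑1‑(2,4,6‑trihydroxy‑3‑methoxyphenyl)ethan‑1‑one | COc1cc(CC(=O)c2c(O)cc(O)c(OC)c2O)cc(O)c1OC
A4 | alternative 1 | 5,7‑dihydroxy‑3‑(3‑hydroxy‑4,5‑dimethoxyphenyl)‑8‑methoxy‑4H‑chromen‑4‑one | COc1cc(-c2coc3c(OC)c(O)cc(O)c3c2=O)cc(O)c1OC
A5 | alternative 2 | 3‑iodo‑6‑methoxy‑5,7‑bis(methoxymethoxy)‑4H‑chromen‑4‑one | COCOc1cc2occ(I)c(=O)c2c(OCOC)c1OC
A6 | alternative 2 | 1‑[2‑hydroxy‑5‑methoxy‑4,6‑bis(methoxymethoxy)phenyl]ethan‑1‑one | CC(=O)c1c(O)cc(OCOC)c(OC)c1OCOC
A7 | alternative 3 | 3,4‑dimethoxy‑5‑(methoxymethoxy)benzaldehyde | COCOc1cc(C=O)cc(OC)c1OC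
A8 | alternative 3 | (E)‑1‑[2‑hydroxy‑5‑methoxy‑4,6‑bis(methoxymethoxy)phenyl]‑3‑[3,4‑dimethoxy‑5‑(methoxymethoxy)phenyl]prop‑2‑en‑1‑one | COCOc1cc(/C=C/C(=O)c2c(O)cc(OCOC)c(OC)c2OCOC)cc(OC)c1OC
A9 | alternative 3 | 1‑[2‑hydroxy‑5‑methoxy‑4,6‑bis(methoxymethoxy)phenyl]‑3,3‑dimethoxy‑2‑[3,4‑dimethoxy‑5‑(methoxymethoxy)phenyl]propan‑1‑one (racemic) | COCOc1cc(C(C(OC)OC)C(=O)c2c(O)cc(OCOC)c(OC)c2OCOC)cc(OC)c1OC
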